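## The problem

CNP0170480.5 is a spiro-biflavonoid in which a 3,5,7-trihydroxychroman-4-one (ring A, O1, C2, C3, C4) shares C2 as a spiro atom with a cross-conjugated cyclohexa-2,5-dienone (ring C: C1′ = C2, C2′ to C6′, carbonyl at C4′). On one flank the dienone is fused through O–C2′ and the benzylic carbon Cα, which is bonded to C3, into a 2-aryl-2,3-dihydrofuran; on the other flank it is fused through O–C6′ and C5′ into the pyran ring of a 2,3-cis flavan-3-ol (C2″, C3″, C4″). Of the five stereocentres, C2 (S), C3 (R) and Cα (S) are contiguous, while C2″ (S) and C3″ (S) are remote from them. C3 can control both of its neighbours: the furan can only be cis-fused to the chromanone, so C3 decides which of the two oxygenated ring C carbons enters the furan and thereby fixes C2, and the aryl group on Cα prefers the convex face, cis to the 3-OH. The flavan pair is too far from the core to be controlled by it and has to be brought in as a single enantiomer onto an enantiopure core. Three features will not survive rough treatment: the tertiary C3–OH is β to the dienone through C2, so base opens a retro-aldol path that cleaves C2–C3 and aromatises ring C; the two benzylic C–O bonds (Cα–O and C2″–O) are para-oxygenated benzylic ethers of vinylogous ester oxygens, which ionise in acid and are at risk under hydrogenolysis; and the free polyphenol is easily oxidised. The dienone should therefore appear late and the last steps should be neutral. The feature that makes the key step possible is the substitution of C2, which bears O1 and C3 and lies between the oxygenated carbons C2′ and C6′: this is the pattern of C2 of a cyclohexane-1,3-dione after carbenoid O–H insertion into a phenol and aldol addition to the central carbonyl of a 1,3-diarylpropane-1,2-dione, and as long as ring C is a saturated, symmetric dione, C2 is not stereogenic and no aromatising retro-aldol exists.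

## Retrosynthesis

**Benzyl ethers (23 from 22).** Target 23 is traced back to its penta-O-benzyl ether 22, so the five O–benzyl bonds are cut last. Benzyl is chosen for all four phenols and for O3″ because it survives base, silyl chemistry, carbenoids and chromium oxidants and leaves under neutral conditions. The forward step must spare the two ring benzylic C–O bonds and the dienone.

**C4′ carbonyl (22 from 21).** The dienone oxygen of 22 is removed to give the bis(enol ether) 21 with a doubly allylic CH2. Carrying the C4′ oxygen from the start would make ring C a dearomatised phloroglucinol with an aromatising retro-aldol path, and it would leave two carbonyls competing for the pyran oxygen. With the oxidation last, the pyran closes when C6′ is the only ketone. The forward step is a bis-allylic C–H oxidation, which has to pick the weakest C–H bond among several benzylic ones.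

**Pyran ring (21 from 10 and 18, through 19 and 20).** The O–C6′ enol ether bond and the C5′–C4″ bond are cut: bis(enol ether) 21 opens to the diol ketone 20, which comes by desilylation from the alkylated ketone 19, itself assembled from ketone 10 and triflate 18. Cutting O–C2″ instead would mean closing at a benzylic cation, which favours the 2,3-trans flavan. A hetero-Diels–Alder annulation would give no control over the remote pair. Closing by addition of the C2″ hydroxyl to the C6′ ketone and dehydration breaks no bond at a stereocentre, so the cis pair is delivered intact from 18. Ketone 10 has a single enolisable position, so the alkylation is regiochemically unambiguous. The forward reaction must achieve an SN2 alkylation at a β-oxygenated primary carbon.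

**Three-carbon fragment (18 from 17, 16, 15; 15 from 13 and 14; 13 from 11 and 12).** Triflate 18 comes from alcohol 17, which arises by reductive removal of the auxiliary from the silyl ether 16 of aldol 15. The C2″–C3″ bond of 15 is cut by an auxiliary-controlled syn-glycolate aldol between imide 13 and aldehyde 14, and 13 is the acylation product of oxazolidinone 11 with acid chloride 12. Dihydroxylation of a cinnamate would give the same syn diol, but the two hydroxyls would then have to be told apart. The aldol delivers them already differentiated, one as a benzyl ether (O3″) and one free (O2″, silylated in 16).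

**Furan ring (10 from 9, 9 from 8).** Ketone 10 is the silyl ether of 9, and in 9 the O–Cα bond is cut to give the benzyl-substituted spiro trione 8, in which ring C is a symmetric 1,3-dione. Closure desymmetrises ring C and fixes C2 and Cα from C3 alone. The alternative, carrying an oxygen on Cα through the key step, would place a labile stereocentre next to the reacting ketone. The forward step must oxidise one benzylic C–H bond and stop there. Silylation of the tertiary alcohol of 9 to give 10 blocks retro-aldol during the enolate step.

**Chromanone ring, the key disconnection (8 from 4 and 6, through 7).** The O1–C2 and C2–C3 bonds of 8 are cut together. This removes the spiro centre, the tertiary alcohol and the heterocycle in one operation and leaves the ortho-acylphenol 4 and the symmetric diazo dione 6. Cutting C3–Cα or C3–C4 instead would keep the spiro C–O bond, the hardest bond in the molecule, for a separate step. The forward reaction must insert the carbenoid into the phenol O–H, then add the enol 7 to the alkyl ketone of the 1,2-dione with control of the ketone face.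

**Precursors (4 from 3, 2, 1; 6 from 5).** Dione 4 has the complete C6–C3–C6 skeleton and oxygen pattern of phloretin 1. Selective tribenzylation to 2, enolate hydroxylation to 3 and acyloin oxidation give 4 in three steps. Diazo transfer to cyclohexane-1,3-dione 5 gives 6.

## Roads not taken

**Alternative 1:** The cut is the C3–Cα bond. The spiro chroman-3,4-dione A1, which already carries the flavan-fused dienone and a 4-(benzyloxy)benzyloxy group on C2′, would be irradiated with visible light. The excited C3 carbonyl oxygen abstracts a benzylic hydrogen of the OCH2Ar group and the 1,5-biradical closes the furan, giving the penta-O-benzyl ether of the target A2, which is the same compound as 22.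
- Merits: the furan closes without a stoichiometric oxidant, the C3–OH and Cα arise together, and only the debenzylation follows A2. In endgame economy this road is better than the chosen one.
- Weak points: two stereocentres, one of them quaternary, come from a biradical collapse controlled only by the spiro centre. The cross-conjugated dienone is itself a photolabile chromophore. A1 has to be made with a defined spiro configuration while it carries a 1,2-dione next to the spiro carbon of a dienone, which is the aromatising fragmentation problem in its sharpest form.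
- Comparison: the chosen plan is longer after its key step, but its stereo-determining steps are ground-state reactions under catalyst, ring-fusion or auxiliary control, and the dienone is unveiled only at the end.

**Alternative 2:** The cuts are the C3–O and C3–Cα bonds. Rh2(OAc)4 would decompose the 3-diazo spirochromanone A3, the carbenoid would form an O–H oxonium ylide in wet solvent, and the ylide would be trapped by 4-(benzyloxy)benzaldehyde A4, which is the same compound as 14, to give the diol A5.
- Merits: it is convergent, and Cα arrives in A5 with its oxygen at the alcohol level, so the furan could close by displacement of a methoxy group with no C–H oxidation. In this respect it is better than the chosen plan, whose furan closure is its least precedented step.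
- Weak points: A3 is a spiro compound on a dimethoxy-dienone (a dearomatised phloroglucinol), so the spiro C–O bond is left unsolved and the aromatising pathway is open from the start. Trapping by A4 must outrun the 1,2-proton shift. Two adjacent stereocentres need both diastereo- and enantiocontrol. After furan closure the second methoxy enone would still have to be turned into the pyran at the α-carbon of a vinylogous ester.
- Comparison: the chosen plan solves the spiro centre and C3 in one step on a non-aromatisable ring and has a regiochemically clean pyran annulation; it pays with a benzylic oxidation.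

**Alternative 3:** The cuts are C5′–C4″, C4″–C3″ and O–C2″. The free enol of the furan-fused core A6 would condense with formaldehyde A7 to the 5′-methylene dione A9, a 1-oxadiene, which would add (Z)-2-[4-(benzyloxy)phenyl]vinyl acetate A8 to give the tetra-O-benzyl target 3″-acetate A10.
- Merits: three bonds and the whole pyran form in one step from achiral partners A7 and A8, and the cis relationship in A10 follows from the (Z)-alkene. In step count it clearly beats the seven steps that the chosen plan spends on this ring (steps 8 to 14).
- Weak points: the new centres are remote from the core stereocentres, so the diene faces are barely differentiated and two diastereomers are expected. Either carbonyl of A9 can act as the heterodiene oxygen, giving linear and angular pyrans. A6 already contains the dienone with the free C3–OH and must survive condensation conditions. The polarity of A8 is set by two competing donors.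
- Comparison: the chosen plan sets against the shorter annulation an auxiliary-controlled absolute configuration and a ring closure onto the only ketone present.

Key step: step 5

## Route

Assumption: compound 4 is drawn and numbered as the open-chain 1,2-dione; it is expected to rest mainly as its ring tautomer (the 2-benzyl-2-hydroxybenzofuran-3(2H)-one hemiketal) together with some enol, all of which interconvert and react through the open form.

In step 5, (R,R)-t-Bu-box is 2,2′-(propane-2,2-diyl)bis[(4R)-4-tert-butyl-4,5-dihydro-1,3-oxazole].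

Step 1
Reactants: 1 phloretin
Product: 2 1-[2,4-bis(benzyloxy)-6-hydroxyphenyl]-3-[4-(benzyloxy)phenyl]propan-1-one
Conditions: BnBr (3.1 equiv), K2CO3 (3.5 equiv), DMF, 0 → 25 °C
Reagents that add atoms: benzyl bromide, BrCc1ccccc1
Why: Williamson etherification; the para hydroxyls and one ortho hydroxyl react, while the second ortho hydroxyl is held in a hydrogen bond to the ketone and should stay free under carbonate conditions.

Step 2
Reactants: 2 1-[2,4-bis(benzyloxy)-6-hydroxyphenyl]-3-[4-(benzyloxy)phenyl]propan-1-one
Product: 3 (±)-1-[2,4-bis(benzyloxy)-6-hydroxyphenyl]-3-[4-(benzyloxy)phenyl]-2-hydroxypropan-1-one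
Conditions: KN(SiMe3)2 (2.3 equiv), THF, −78 °C; 2-(phenylsulfonyl)-3-phenyloxaziridine (1.2 equiv), −78 °C; AcOH quench
Reagents that add atoms: 2-(phenylsulfonyl)-3-phenyloxaziridine, O=S(=O)(c1ccccc1)N1OC1c1ccccc1
Why: Enolate hydroxylation with an N-sulfonyloxaziridine on the phenoxide/enolate dianion; C2 is the only enolisable position, and the racemic carbinol is of no consequence because it is oxidised in the next step.

Step 3
Reactants: 3 (±)-1-[2,4-bis(benzyloxy)-6-hydroxyphenyl]-3-[4-(benzyloxy)phenyl]-2-hydroxypropan-1-one
Product: 4 1-[2,4-bis(benzyloxy)-6-hydroxyphenyl]-3-[4-(benzyloxy)phenyl]propane-1,2-dione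
Conditions: Dess–Martin periodinane (1.3 equiv), CH2Cl2, 0 → 25 °C
Reagents that add atoms: none
Why: Dess–Martin oxidation converts acyloins into 1,2-diones without C–C cleavage; the chelated, acyl-deactivated phenol should exchange onto iodine far more slowly than the secondary alcohol.

Step 4
Reactants: 5 cyclohexane-1,3-dione
Product: 6 2-diazocyclohexane-1,3-dione
Conditions: 4-acetamidobenzenesulfonyl azide (1.05 equiv), Et3N, MeCN, 0 → 25 °C
Reagents that add atoms: 4-acetamidobenzenesulfonyl azide, CC(=O)Nc1ccc(cc1)S(=O)(=O)N=[N+]=[N-]
Why: Regitz diazo transfer to the active methylene of a cyclic 1,3-dione.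

Step 5
Reactants: 4 1-[2,4-bis(benzyloxy)-6-hydroxyphenyl]-3-[4-(benzyloxy)phenyl]propane-1,2-dione; 6 2-diazocyclohexane-1,3-dione
Product: 8 (3R)-5,7-bis(benzyloxy)-3-[4-(benzyloxy)benzyl]-3-hydroxyspiro[chromane-2,1′-cyclohexane]-2′,4,6′-trione, via aryloxy-dione enol 7 (not isolated)
Conditions: Rh2(OAc)4 (2 mol %), Cu(OTf)2 (10 mol %), (R,R)-t-Bu-box (11 mol %), 4 Å MS, PhF, 25 °C, slow addition of 6 (1.5 equiv); then 0 °C
Reagents that add atoms: none
Why: Rh2(OAc)4 converts 6 into an electrophilic carbenoid that is attacked by the phenol oxygen of the open tautomer of 4; proton transfer in the oxonium ylide gives the 2-aryloxy-1,3-dione as its enol 7 (O1–C2 formed). The divalent copper–bis(oxazoline) complex then chelates the two carbonyl oxygens of the 1,2-dione, and the enol adds through C2 to the ketone remote from ring A, closing the chromanone ring in a 6-exo-trig aldol (C2–C3 formed). The closest known reactions are the tandem carbenoid O–H insertion/intramolecular aldol of diazo carbonyl compounds with 2-acylphenols, the O–H insertion of 2-diazo-1,3-diones into phenols, and bis(oxazoline)–Cu(OTf)2-catalysed aldol additions to chelating 1,2-dicarbonyl compounds. C3 is the only new stereocentre and is set by the ligand: by analogy with the square-planar chelate model for pyruvate aldols, the (R,R)-ligand should expose the re face of the ketone and give 3R (the enantiomeric ligand is the remedy if the sense proves opposite); C2 is not stereogenic because ring C is still symmetric. Three selectivities are needed: the carbenoid must take the phenol O–H and not the tertiary, acyl-deactivated hemiketal O–H of the ring tautomer (the tautomers interconvert, so the faster-reacting phenol can drain the mixture); the enol must attack the alkyl ketone and not the doubly ortho-substituted aryl ketone (only the former gives a six-membered ring); and the aldol must be stopped under kinetic control, since retro-aldol would racemise C3.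

Step 6
Reactants: 8 (3R)-5,7-bis(benzyloxy)-3-[4-(benzyloxy)benzyl]-3-hydroxyspiro[chromane-2,1′-cyclohexane]-2′,4,6′-trione
Product: 9 furan-fused keto enol ether (2S,3R,αS): Cα bonded to the oxygen on C2′, C2′=C3′ enol ether, C6′ ketone, aryl cis to 3-OH
Conditions: DDQ (1.05 equiv), 4 Å MS, ClCH2CH2Cl, 0 → 40 °C, stopped before full conversion
Reagents that add atoms: none
Why: Proposed new method: DDQ should abstract hydride from the CH2 para to the benzyloxy group to give a quinone-methide-type benzylic cation; the oxygen of the C2′ carbonyl syn to it closes a five-membered oxocarbenium ion and loss of a C3′ proton gives the enol ether, so that only the cis-fused furan can form (C2 becomes S) and the aryl group settles on the convex face cis to the 3-OH (Cα S), reversible ionisation of the new benzylic ether allowing equilibration; the closest known reaction type is the DDQ-mediated dehydrogenative benzylic C–O cyclisation of 4-alkoxyphenyl alkanes carrying a tethered phenol, alcohol or 1,3-dicarbonyl enol (flavan and dihydrofuran formation), here extended to a non-enolised ketone oxygen as nucleophile.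

Step 7
Reactants: 9 furan-fused keto enol ether
Product: 10 3-O-trimethylsilyl ether of 9 (stereocentres unchanged)
Conditions: 1-(trimethylsilyl)imidazole (1.5 equiv), CH2Cl2, 25 °C
Reagents that add atoms: 1-(trimethylsilyl)imidazole, C[Si](C)(C)n1ccnc1
Why: Silylation of a hindered tertiary alcohol with a neutral silyl imidazole that leaves the ketone and the acid-sensitive enol ether alone; the silyl ether removes the alkoxide that would open the retro-aldol path in step 13.

Step 8
Reactants: 11 (R)-4-benzyloxazolidin-2-one; 12 (benzyloxy)acetyl chloride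
Product: 13 (R)-4-benzyl-3-[(benzyloxy)acetyl]oxazolidin-2-one
Conditions: n-BuLi (1.0 equiv), THF, −78 °C; then 12, −78 → 0 °C
Reagents that add atoms: none
Why: N-acylation of the lithiated oxazolidinone with an acid chloride.

Step 9
Reactants: 13 (R)-4-benzyl-3-[(benzyloxy)acetyl]oxazolidin-2-one; 14 4-(benzyloxy)benzaldehyde
Product: 15 (4R)-4-benzyl-3-{(2R,3S)-2-(benzyloxy)-3-[4-(benzyloxy)phenyl]-3-hydroxypropanoyl}oxazolidin-2-one
Conditions: Bu2BOTf (1.1 equiv), Et3N (1.3 equiv), CH2Cl2, −78 → 0 °C; 14, −78 → 0 °C; pH 7 buffer, MeOH, H2O2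
Reagents that add atoms: none
Why: Evans syn-aldol of the (Z)-boron enolate of a glycolyl imide through a chair transition state; the (R)-auxiliary sets both new centres as (2R,3S), the syn pair that becomes the cis C3″/C2″ pair.

Step 10
Reactants: 15 (4R)-4-benzyl-3-{(2R,3S)-2-(benzyloxy)-3-[4-(benzyloxy)phenyl]-3-hydroxypropanoyl}oxazolidin-2-one
Product: 16 (4R)-4-benzyl-3-{(2R,3S)-2-(benzyloxy)-3-[4-(benzyloxy)phenyl]-3-[(triethylsilyl)oxy]propanoyl}oxazolidin-2-one
Conditions: Et3SiCl (1.3 equiv), imidazole (2 equiv), DMF, 0 → 25 °C
Reagents that add atoms: chlorotriethylsilane, CC[Si](Cl)(CC)CC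
Why: Silylation of the secondary benzylic alcohol; the two oxygens are now differentiated as a robust benzyl ether (future 3″-OH) and a labile silyl ether (future ring oxygen).

Step 11
Reactants: 16 (4R)-4-benzyl-3-{(2R,3S)-2-(benzyloxy)-3-[4-(benzyloxy)phenyl]-3-[(triethylsilyl)oxy]propanoyl}oxazolidin-2-one
Product: 17 (2S,3S)-2-(benzyloxy)-3-[4-(benzyloxy)phenyl]-3-[(triethylsilyl)oxy]propan-1-ol
Conditions: LiBH4 (2 equiv), MeOH (2 equiv), THF, 0 °C
Reagents that add atoms: none
Why: Reductive cleavage of the N-acyloxazolidinone with LiBH4 gives the primary alcohol and returns the auxiliary; no stereocentre is touched (the C2 descriptor changes only through the priority rules).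

Step 12
Reactants: 17 (2S,3S)-2-(benzyloxy)-3-[4-(benzyloxy)phenyl]-3-[(triethylsilyl)oxy]propan-1-ol
Product: 18 (2S,3S)-2-(benzyloxy)-3-[4-(benzyloxy)phenyl]-3-[(triethylsilyl)oxy]propyl trifluoromethanesulfonate
Conditions: Tf2O (1.2 equiv), 2,6-lutidine (1.5 equiv), CH2Cl2, −78 °C; used at once
Reagents that add atoms: trifluoromethanesulfonic anhydride, O=S(=O)(OS(=O)(=O)C(F)(F)F)C(F)(F)F
Why: Triflation of a primary alcohol; the triflate is chosen over the iodide because β-alkoxy primary halides are poor partners for ketone enolates.

Step 13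
Reactants: 10 3-O-trimethylsilyl ether of 9; 18 (2S,3S)-2-(benzyloxy)-3-[4-(benzyloxy)phenyl]-3-[(triethylsilyl)oxy]propyl trifluoromethanesulfonate
Product: 19 C5′-alkylated ketone: 10 carrying the (2S,3S)-2-(benzyloxy)-3-[4-(benzyloxy)phenyl]-3-[(triethylsilyl)oxy]propyl group on C5′ (C5′ epimers)
Conditions: LiN(i-Pr)2 (1.05 equiv), THF, −78 °C; 18 (1.3 equiv), −78 → −30 °C
Reagents that add atoms: none
Why: SN2 alkylation of the kinetic lithium enolate; C5′ is the only enolisable position (C1′ is quaternary, C4 has no α-hydrogen), and the new C5′ centre is erased in step 14.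

Step 14
Reactants: 19 C5′-alkylated ketone
Product: 21 pentacyclic bis(enol ether) (4′-deoxo form of 22), via diol ketone 20 (not isolated)
Conditions: HF·pyridine, pyridine, THF, 0 → 25 °C; then pyridinium p-toluenesulfonate (10 mol %), 4 Å MS, PhH, 60 °C
Reagents that add atoms: none
Why: Fluoride desilylation followed by acid-catalysed cyclodehydration of a δ-hydroxy ketone (hemiketal, then enol ether); no bond at C2″ or C3″ is broken, so the cis pair is retained, the double bond can only form towards C5′, and only the six-membered ring is possible because O3″ is benzylated. The weak acid is chosen to keep the para-alkoxybenzylic alcohol from ionising.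

Step 15
Reactants: 21 pentacyclic bis(enol ether)
Product: 22 penta-O-benzyl ether of the target
Conditions: (C5H5NH)2Cr2O7 (0.5 equiv), t-BuOOH (4 equiv), Celite, PhH, 10 → 25 °C
Reagents that add atoms: tert-butyl hydroperoxide, CC(C)(C)OO
Why: Hexavalent chromium/t-BuOOH bis-allylic oxidation of a 3,3-disubstituted cyclohexa-1,4-diene to the cross-conjugated dienone, a reaction known for alkoxy-substituted Birch-type dienes; the C4′ hydrogens, flanked by two enol ethers, are the weakest C–H bonds in the molecule, the quaternary C1′ rules out aromatisation, and the neutral medium avoids the retro-aldol.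

Step 16
Reactants: 22 penta-O-benzyl ether of the target
Product: 23 CNP0170480.5
Conditions: H2 (1 atm), 10 % Pd/C, EtOAc/MeOH, 25 °C, stopped at the calculated uptake
Reagents that add atoms: none
Why: Hydrogenolysis of aryl and alkyl benzyl ethers under neutral conditions; the tri- and tetrasubstituted double bonds of the doubly β-oxygenated dienone and the hindered secondary ring benzylic C–O bonds should react much more slowly than the primary O-benzyl groups.

## Compound list

1 | phloretin, 3-(4-hydroxyphenyl)-1-(2,4,6-trihydroxyphenyl)propan-1-one | O=C(CCc1ccc(O)cc1)c1c(O)cc(O)cc1O | starting material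
2 | 1-[2,4-bis(benzyloxy)-6-hydroxyphenyl]-3-[4-(benzyloxy)phenyl]propan-1-one | O=C(CCc1ccc(OCc2ccccc2)cc1)c1c(O)cc(OCc2ccccc2)cc1OCc1ccccc1 | intermediate
3 | (±)-1-[2,4-bis(benzyloxy)-6-hydroxyphenyl]-3-[4-(benzyloxy)phenyl]-2-hydroxypropan-1-one | O=C(C(O)Cc1ccc(OCc2ccccc2)cc1)c1c(O)cc(OCc2ccccc2)cc1OCc1ccccc1 | intermediate
4 | 1-[2,4-bis(benzyloxy)-6-hydroxyphenyl]-3-[4-(benzyloxy)phenyl]propane-1,2-dione (open-chain tautomer) | Oc1cc(OCc2ccccc2)cc(OCc2ccccc2)c1C(=O)C(=O)Cc1ccc(OCc2ccccc2)cc1 | intermediate
5 | cyclohexane-1,3-dione | O=C1CCCC(=O)C1 | starting material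
6 | 2-diazocyclohexane-1,3-dione | O=C1CCCC(=O)C1=[N+]=[N-] | intermediate
7 | 2-{3,5-bis(benzyloxy)-2-[3-(4-(benzyloxy)phenyl)-2-oxopropanoyl]phenoxy}-3-hydroxycyclohex-2-en-1-one (not isolated) | O=C1CCCC(O)=C1Oc1cc(OCc2ccccc2)cc(OCc2ccccc2)c1C(=O)C(=O)Cc1ccc(OCc2ccccc2)cc1 | intermediate
8 | (3R)-5,7-bis(benzyloxy)-3-[4-(benzyloxy)benzyl]-3-hydroxyspiro[chromane-2,1′-cyclohexane]-2′,4,6′-trione | O=C1CCCC(=O)C12Oc1cc(OCc3ccccc3)cc(OCc3ccccc3)c1C(=O)[C@@]2(O)Cc1ccc(OCc2ccccc2)cc1 | intermediate
9 | furan-fused keto enol ether, (2S,3R,αS): 5,7-bis(benzyloxy)-3-hydroxychroman-4-one spiro at C2 to a cyclohex-2′-en-6′-one, with C3–CαH[4-(benzyloxy)phenyl]–O–C2′ closing a 2,3-dihydrofuran; aryl cis to 3-OH | C1C=C2O[C@@H](c3ccc(OCc4ccccc4)cc3)[C@]3(O)C(=O)c4c(OCc5ccccc5)cc(OCc5ccccc5)cc4O[C@]23C(=O)C1 | intermediate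
10 | 3-O-trimethylsilyl ether of 9, stereocentres unchanged | C1C=C2O[C@@H](c3ccc(OCc4ccccc4)cc3)[C@]3(O[Si](C)(C)C)C(=O)c4c(OCc5ccccc5)cc(OCc5ccccc5)cc4O[C@]23C(=O)C1 | intermediate
11 | (R)-4-benzyloxazolidin-2-one | O=C1N[C@H](Cc2ccccc2)CO1 | starting material
12 | (benzyloxy)acetyl chloride | O=C(Cl)COCc1ccccc1 | starting material
13 | (R)-4-benzyl-3-[(benzyloxy)acetyl]oxazolidin-2-one | O=C(COCc1ccccc1)N1[C@H](Cc2ccccc2)COC1=O | intermediate
14 | 4-(benzyloxy)benzaldehyde | O=Cc1ccc(OCc2ccccc2)cc1 | starting material
15 | (4R)-4-benzyl-3-{(2R,3S)-2-(benzyloxy)-3-[4-(benzyloxy)phenyl]-3-hydroxypropanoyl}oxazolidin-2-one | O=C([C@H](OCc1ccccc1)[C@@H](O)c1ccc(OCc2ccccc2)cc1)N1[C@H](Cc2ccccc2)COC1=O | intermediate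
16 | (4R)-4-benzyl-3-{(2R,3S)-2-(benzyloxy)-3-[4-(benzyloxy)phenyl]-3-[(triethylsilyl)oxy]propanoyl}oxazolidin-2-one | O=C([C@H](OCc1ccccc1)[C@@H](O[Si](CC)(CC)CC)c1ccc(OCc2ccccc2)cc1)N1[C@H](Cc2ccccc2)COC1=O | intermediate
17 | (2S,3S)-2-(benzyloxy)-3-[4-(benzyloxy)phenyl]-3-[(triethylsilyl)oxy]propan-1-ol | OC[C@H](OCc1ccccc1)[C@@H](O[Si](CC)(CC)CC)c1ccc(OCc2ccccc2)cc1 | intermediate
18 | (2S,3S)-2-(benzyloxy)-3-[4-(benzyloxy)phenyl]-3-[(triethylsilyl)oxy]propyl trifluoromethanesulfonate | O=S(=O)(OC[C@H](OCc1ccccc1)[C@@H](O[Si](CC)(CC)CC)c1ccc(OCc2ccccc2)cc1)C(F)(F)F | intermediate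
19 | C5′-alkylated ketone: 10 with the (2S,3S)-2-(benzyloxy)-3-[4-(benzyloxy)phenyl]-3-[(triethylsilyl)oxy]propyl group on C5′, mixture of C5′ epimers | C1C=C2O[C@@H](c3ccc(OCc4ccccc4)cc3)[C@]3(O[Si](C)(C)C)C(=O)c4c(OCc5ccccc5)cc(OCc5ccccc5)cc4O[C@]23C(=O)C1C[C@H](OCc1ccccc1)[C@@H](O[Si](CC)(CC)CC)c1ccc(OCc2ccccc2)cc1 | intermediate
20 | diol ketone: 19 without both silyl groups (3-OH and C2″-OH free; not isolated) | C1C=C2O[C@@H](c3ccc(OCc4ccccc4)cc3)[C@]3(O)C(=O)c4c(OCc5ccccc5)cc(OCc5ccccc5)cc4O[C@]23C(=O)C1C[C@H](OCc1ccccc1)[C@@H](O)c1ccc(OCc2ccccc2)cc1 | intermediate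
21 | pentacyclic bis(enol ether), 4′-deoxo form of 22 (C4′ is CH2; C2 S, C3 R, Cα S, C2″ S, C3″ S) | C1C=C2O[C@@H](c3ccc(OCc4ccccc4)cc3)[C@]3(O)C(=O)c4c(OCc5ccccc5)cc(OCc5ccccc5)cc4O[C@]23C2=C1C[C@H](OCc1ccccc1)[C@H](c1ccc(OCc3ccccc3)cc1)O2 | intermediate
22 | penta-O-benzyl ether of the target (benzyl on O5, O7, both 4-hydroxyphenyl oxygens and O3″; 3-OH free) | O=C1C=C2O[C@@H](c3ccc(OCc5ccccc5)cc3)[C@]3(O)C(=O)c4c(OCc5ccccc5)cc(OCc5ccccc5)cc4O[C@]23C2=C1C[C@H](OCc1ccccc1)[C@H](c1ccc(OCc3ccccc3)cc1)O2 | intermediate
23 | CNP0170480.5 | O=C1C=C2O[C@@H](c3ccc(O)cc3)[C@]3(O)C(=O)c4c(O)cc(O)cc4O[C@]23C2=C1C[C@H](O)[C@H](c1ccc(O)cc1)O2 | target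

## Step count and least certain steps

Total: 16 steps. Longest linear sequence: 10 steps from phloretin (steps 1, 2, 3, 5, 6, 7, 13, 14, 15, 16); the fragment branch has 5 steps (8 to 12) and the diazo branch 1 step (4).

**Step 6 (proposed new method).** Two processes are likely to go wrong:
- Hydride abstraction may be slow, because the benzylic CH2 is inductively deactivated by the adjacent carbinol and carbonyl groups.
- The product may be oxidised further, either at its new benzylic ether C–H or at the allylic positions of its enol ether.

The fallback brings the benzylic oxygen in before the spiro-annulation instead of oxidising a C–H bond after it, and uses only known reaction types (ketone α-bromination, benzylic solvolysis, the reaction of step 5, Lewis-acid SN1 etherification). It sets out from 4. α-Bromination through the enol of the open tautomer (CuBr2, EtOAc/CHCl3, reflux) would give 1-[2,4-bis(benzyloxy)-6-hydroxyphenyl]-3-[4-(benzyloxy)phenyl]-3-bromopropane-1,2-dione F1. Solvolysis in methanol (NaHCO3, 25 °C) would give the 3-methoxy dione F2. F2 is taken through the conditions of step 5 with 6 to give the 3-[aryl(methoxy)methyl] spiro trione F3 as a mixture of benzylic epimers. The mixture is of no consequence, because BF3·OEt2 (CH2Cl2, −40 °C) ionises the benzylic ether to the same cation that step 6 aims at, and its capture by the C2′ carbonyl oxygen brings the route back at 9.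

**Step 5 (key step).** Two processes are likely to go wrong:
- The carbenoid may be captured by the hemiketal hydroxyl of the ring tautomer of 4 instead of the phenol.
- Enantiocontrol may be lost through a background or reversible aldol.

The fallback separates insertion from ring closure and keeps the 1,2-dione absent while the carbenoid is present. It sets out from 3. Et3SiCl/imidazole should silylate the secondary hydroxyl and leave the chelated phenol, giving the 2-(triethylsilyloxy) ketone F4. Rh2(OAc)4 and 6 then insert into the only free O–H to give the aryloxy-dione enol F5. HF·pyridine frees the acyloin F6, and a Dess–Martin oxidation at 0 °C generates 7. Compound 7 is then cyclised by the preformed bis(oxazoline)–Cu(OTf)2 complex alone at −20 °C, which brings the route back at 8.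

**Step 13.** The likely failure is slow SN2 displacement at the β-oxygenated, β-branched primary carbon, with O-alkylation of the enolate or decomposition of the triflate taking over. The fallback replaces alkylation by carbonyl addition. It sets out from 17: Dess–Martin oxidation gives (2R,3S)-2-(benzyloxy)-3-[4-(benzyloxy)phenyl]-3-[(triethylsilyl)oxy]propanal F7. Addition of the lithium enolate of 10 gives the β-hydroxy ketone F8. Burgess dehydration gives the exocyclic enone F9, and conjugate reduction with [(Ph3P)CuH]6 brings the route back at 19.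

**Step 16.** The likely failure is hydrogenolysis of the ring benzylic C–O bonds at Cα and C2″ (both are benzylic vinylogous esters), or saturation of a dienone double bond, before the secondary O3″ benzyl ether is gone. The fallback removes the benzyl groups without hydrogen: from 22, BCl3 with pentamethylbenzene as cation scavenger (CH2Cl2, −78 °C) leads directly to 23, so that no new compound arises on the way and the entry for this fallback is F0.

## Further compounds

F1 | step 6 | 1-[2,4-bis(benzyloxy)-6-hydroxyphenyl]-3-[4-(benzyloxy)phenyl]-3-bromopropane-1,2-dione | BrC(C(=O)C(=O)c1c(O)cc(OCc2ccccc2)cc1OCc1ccccc1)c1ccc(OCc2ccccc2)cc1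
F2 | step 6 | 1-[2,4-bis(benzyloxy)-6-hydroxyphenyl]-3-[4-(benzyloxy)phenyl]-3-methoxypropane-1,2-dione | COC(C(=O)C(=O)c1c(O)cc(OCc2ccccc2)cc1OCc1ccccc1)c1ccc(OCc2ccccc2)cc1
F3 | step 6 | (3R)-5,7-bis(benzyloxy)-3-{[4-(benzyloxy)phenyl](methoxy)methyl}-3-hydroxyspiro[chromane-2,1′-cyclohexane]-2′,4,6′-trione, benzylic epimers | O=C1CCCC(=O)C12Oc1cc(OCc3ccccc3)cc(OCc3ccccc3)c1C(=O)[C@@]2(O)C(OC)c1ccc(OCc2ccccc2)cc1
F4 | step 5 | 1-[2,4-bis(benzyloxy)-6-hydroxyphenyl]-3-[4-(benzyloxy)phenyl]-2-[(triethylsilyl)oxy]propan-1-one | CC[Si](CC)(CC)OC(Cc1ccc(OCc2ccccc2)cc1)C(=O)c1c(O)cc(OCc2ccccc2)cc1OCc1ccccc1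
F5 | step 5 | 2-{3,5-bis(benzyloxy)-2-[3-(4-(benzyloxy)phenyl)-2-[(triethylsilyl)oxy]propanoyl]phenoxy}-3-hydroxycyclohex-2-en-1-one | CC[Si](CC)(CC)OC(Cc1ccc(OCc2ccccc2)cc1)C(=O)c1c(OC2=C(O)CCCC2=O)cc(OCc2ccccc2)cc1OCc1ccccc1
F6 | step 5 | 2-{3,5-bis(benzyloxy)-2-[3-(4-(benzyloxy)phenyl)-2-hydroxypropanoyl]phenoxy}-3-hydroxycyclohex-2-en-1-one | OC(Cc1ccc(OCc2ccccc2)cc1)C(=O)c1c(OC2=C(O)CCCC2=O)cc(OCc2ccccc2)cc1OCc1ccccc1
F7 | step 13 | (2R,3S)-2-(benzyloxy)-3-[4-(benzyloxy)phenyl]-3-[(triethylsilyl)oxy]propanal | O=C[C@H](OCc1ccccc1)[C@@H](O[Si](CC)(CC)CC)c1ccc(OCc2ccccc2)cc1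
F8 | step 13 | aldol adduct of 10 (at C5′) with F7, β-hydroxy ketone, mixture at C5′ and the new carbinol | C1C=C2O[C@@H](c3ccc(OCc4ccccc4)cc3)[C@]3(O[Si](C)(C)C)C(=O)c4c(OCc5ccccc5)cc(OCc5ccccc5)cc4O[C@]23C(=O)C1C(O)[C@H](OCc1ccccc1)[C@@H](O[Si](CC)(CC)CC)c1ccc(OCc2ccccc2)cc1
F9 | step 13 | C5′-alkylidene ketone (exocyclic enone) from dehydration of F8 | C1C=C2O[C@@H](c3ccc(OCc4ccccc4)cc3)[C@]3(O[Si](C)(C)C)C(=O)c4c(OCc5ccccc5)cc(OCc5ccccc5)cc4O[C@]23C(=O)C1=C[C@H](OCc1ccccc1)[C@@H](O[Si](CC)(CC)CC)c1ccc(OCc2ccccc2)cc1
F0 | step 16 | none | none
A1 | alternative 1 | spiro chroman-3,4-dione carrying the flavan-fused dienone and a 4-(benzyloxy)benzyloxy group on C2′ | O=C1C=C(OCc2ccc(OCc3ccccc3)cc2)[C@]2(Oc3cc(OCc4ccccc4)cc(OCc4ccccc4)c3C(=O)C2=O)C2=C1C[C@H](OCc1ccccc1)[C@H](c1ccc(OCc3ccccc3)cc1)O2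
A2 | alternative 1 | penta-O-benzyl ether of the target (identical with 22) | O=C1C=C2O[C@@H](c3ccc(OCc5ccccc5)cc3)[C@]3(O)C(=O)c4c(OCc5ccccc5)cc(OCc5ccccc5)cc4O[C@]23C2=C1C[C@H](OCc1ccccc1)[C@H](c1ccc(OCc3ccccc3)cc1)O2
A3 | alternative 2 | 5,7-bis(benzyloxy)-3-diazo-2′,6′-dimethoxyspiro[chromane-2,1′-cyclohexa-2′,5′-diene]-4,4′-dione | COC1=CC(=O)C=C(OC)C12Oc1cc(OCc3ccccc3)cc(OCc3ccccc3)c1C(=O)C2=[N+]=[N-]
A4 | alternative 2 | 4-(benzyloxy)benzaldehyde (identical with 14) | O=Cc1ccc(OCc2ccccc2)cc1
A5 | alternative 2 | 3-hydroxy-3-[aryl(hydroxy)methyl] spirochromanone on the 2′,6′-dimethoxy dienone | COC1=CC(=O)C=C(OC)C12Oc1cc(OCc3ccccc3)cc(OCc3ccccc3)c1C(=O)[C@@]2(O)[C@@H](O)c1ccc(OCc2ccccc2)cc1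
A6 | alternative 3 | furan-fused core as its free enol (6′-hydroxy dienone) | O=C1C=C2O[C@@H](c3ccc(OCc4ccccc4)cc3)[C@]3(O)C(=O)c4c(OCc5ccccc5)cc(OCc5ccccc5)cc4O[C@]23C(O)=C1
A7 | alternative 3 | formaldehyde | C=O
A8 | alternative 3 | (Z)-2-[4-(benzyloxy)phenyl]vinyl acetate | CC(=O)O/C=C\c1ccc(OCc2ccccc2)cc1
A9 | alternative 3 | 5′-methylene-4′,6′-dione of the furan-fused core (Knoevenagel product) | O=C1C=C2O[C@@H](c3ccc(OCc4ccccc4)cc3)[C@]3(O)C(=O)c4c(OCc5ccccc5)cc(OCc5ccccc5)cc4O[C@]23C(=O)C1=C
A10 | alternative 3 | tetra-O-benzyl target 3″-acetate | O=C1C=C2O[C@@H](c3ccc(OCc5ccccc5)cc3)[C@]3(O)C(=O)c4c(OCc5ccccc5)cc(OCc5ccccc5)cc4O[C@]23C2=C1C[C@H](OC(C)=O)[C@H](c1ccc(OCc3ccccc3)cc1)O2
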